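The rate constants belong to no real substance.

Substrate left late in this flask is a store from which target can still be made, so the target then standing is tied to that leftover. Two chemists argue over how.

substrate 0.050 M; reagent in the second phase 1.50 equiv; time 25 min; volume of the second phase over the first 1.0

    reagent in the reaction phase ⇌ reagent in the second phase, rate k1*([reagent in the reaction phase] - [reagent in the second phase]/K1) per volume of the first phase (K1 = 0.68, k1 = 0.055 min⁻¹)
    2 substrate → homo dimer (k2 = 1.0 M⁻¹ min⁻¹)
    substrate ⇌ dormant form (K3 = 0.75, k3 = 0.044 min⁻¹)
    reagent in the reaction phase + target → over-reacted product (k4 = 2.9 M⁻¹ min⁻¹)
    target → over-reaction product (k5 = 0.077 min⁻¹)
    substrate + reagent in the reaction phase → target (k6 = 5.0 M⁻¹ min⁻¹)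

- a species is counted by the substrate in it: one homo dimer counts as two
- two of one species on the left: rate k times its square, two consumed each time
- in the second phase: reagent in the second phase; everything else is in the first
- charges count per volume of the first phase; a concentration in a rate is the amount of a species over the volume of its own phase; every rate counts per litre of the first phase
- run time (flask): 25 min

- how much target there is at 25 min, in percent of the substrate charged
- the change that raises the amount of target at 25 min, in percent of the substrate charged most ("none" if none brings more than 2 percentage points) (spring / noon / none)
- amount of target at 25 min, in percent of the substrate charged, after spring

The first holds a supply view: target is what the reagent reaches. In this flask the reagent crosses with a half-time of 5.10 min, which is shorter than the run, and at balance 59.5% of it stands in the reaction phase. With half the charge taken as spent, that is 0.0223 M. Substrate then goes to target at 0.112 min⁻¹ against 0.100 min⁻¹ to homo dimer at the start, so she claims 52.7% of the charge as target, and more with double the reagent.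

I hold the second view: target is also lost, by itself and with reagent, at 0.142 min⁻¹, which is faster than substrate goes to target. I carry the holding ratio, the target per substrate at which target is made just as fast as it is lost, here 0.787. The even case is one, and this flask stands below it, so by this reckoning target at balance stands under the leftover substrate.

Substrate falling at the first rate, target lost at the second, and her share give me 6.35%. Doubling the reagent lifts the loss to 0.206 min⁻¹ and gives 1.80%. Doubling the transfer leaves these balance figures as they are, so my choice is none.

The forecast, on my side but with other figures, gives 8.5% (7% to 10.5%), none, and 3% (1.8% to 4.5%), on the ground that “More reagent or faster transfer only moves the peak earlier and speeds the loss”.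

The flask gives 8.62% of target, far under the supply claim and above my figure. Doubling the reagent moves it by −4.7 percentage points to 3.89%, doubling the transfer moves it by −0.96 points, and the best change is none.

In this flask, each step taken net, target was made 1.86 times as fast as it was used up at 6.24 min, the stretch where the supply view holds, but at 25.0 min making stood at 0.585 of the loss. The holding ratio of 0.787 on the 6.58% of substrate left gives a balance of 5.18%, less than the 8.62% of target standing; in the neighbour flask charged with 0.20 M of substrate the same rule gives a ratio of 1.33, and on its 0.598% of substrate a balance of 0.795%, less than the 1.22% of target read there at 25.0 min.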